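The cyclohexene ring is numbered C1 (heptenyl), C2 (CH2OH), C3, C4 (diol), C5 (acid chain), C6 (OH). Its tetrasubstituted C1=C2 bond bears two carbon substituents, and the C5 chain and C6 oxygen share one face. Removing the C3/C4 hydroxyls therefore uncovers a cyclohexa-1,3-diene-1-carboxylate, the signature of a 2-pyrone cycloaddition followed by CO2 loss. The plan rests on cutting C4-C5 and C1-C6. A copper-bis(oxazoline)-catalysed inverse-demand Diels-Alder reaction joins a 3-carbomethoxy-4-(acetoxymethyl)-2-pyrone to a Z silyl enol ether that already holds the whole enoate chain, forming both bonds, the carbocycle and the C5/C6 stereocentres at once. Decarboxylation, anti dihydroxylation, a transient C1/C2 butenolide and Julia-Kocienski olefination finish the synthesis.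

Key step: step 8

Convention: the core numbering above is used for all carbocyclic compounds. With C1 to C6 drawn clockwise, the C3 and C4 oxygens point toward the viewer and the C5 chain and C6 oxygen point away. TBS = tert-butyldimethylsilyl.

Assumption: the (S,S)-tBu-box copper complex is taken to give the endo adduct with the configuration drawn. If the sense of induction is the opposite, the equally available (R,R) ligand is used and nothing else changes.

Step 1
Reactants: 1 dimethyl malonate; 2 4,4-dimethoxybutan-2-one
Product: 3 dimethyl 2-(4,4-dimethoxybutan-2-ylidene)malonate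
Conditions: TiCl4 (2 equiv), pyridine (4 equiv), THF, 0 °C to rt
Reagents that add atoms: none
Why: The TiCl4/pyridine variant of the Knoevenagel condensation is the established way to condense a malonic diester with a methyl ketone; it engages the carbonyl carbon and not the acetal carbon, so the methyl group ends up at pyrone C4, and partial loss of methanol to the dienyl ether would be harmless because that compound closes to the same pyrone.

Step 2
Reactants: 3 dimethyl 2-(4,4-dimethoxybutan-2-ylidene)malonate
Product: 5 methyl 4-methyl-2-oxo-2H-pyran-3-carboxylate, via dimethyl 2-(4-oxobutan-2-ylidene)malonate 4 (not isolated)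
Conditions: HCO2H-H2O (95:5), 90 °C
Reagents that add atoms: water, O
Why: Acetal hydrolysis followed by acid-catalysed enol lactonisation, the closure used for the parent 3-carbomethoxy-2-pyrone, should work because one of the two geminal esters is necessarily cis to the aldehyde arm and the pyrone is the thermodynamic sink.

Step 3
Reactants: 5 methyl 4-methyl-2-oxo-2H-pyran-3-carboxylate
Product: 6 methyl 4-(bromomethyl)-2-oxo-2H-pyran-3-carboxylate
Conditions: NBS (1.05 equiv), AIBN (cat.), PhCF3, 85 °C
Reagents that add atoms: N-bromosuccinimide, O=C1CCC(=O)N1Br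
Why: Wohl-Ziegler bromination takes a hydrogen of the C4 methyl group because the derived radical is allylic and delocalised into the pyrone and ester, the ring positions are electron-poor, C3 is blocked, and stopping short of full conversion limits dibromination.

Step 4
Reactants: 6 methyl 4-(bromomethyl)-2-oxo-2H-pyran-3-carboxylate
Product: 7 methyl 4-(acetoxymethyl)-2-oxo-2H-pyran-3-carboxylate
Conditions: KOAc (1.5 equiv), DMF, rt
Reagents that add atoms: potassium acetate, CC(=O)[O-].[K+]
Why: SN2 displacement of the activated primary allylic bromide by weakly basic acetate is fast at room temperature, where pyrone C6 and the methyl ester are not attacked irreversibly.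

Step 5
Reactants: 8 2,3-dihydrofuran; 9 tert-butyl 2-(triphenylphosphoranylidene)propanoate
Product: 11 tert-butyl (E)-6-hydroxy-2-methylhex-2-enoate, via tetrahydrofuran-2-ol 10 (not isolated)
Conditions: HCl (cat.), THF-H2O, 0 °C to rt; NaHCO3; then 9, 45 °C
Reagents that add atoms: water, O
Why: Acid-catalysed hydration of the cyclic enol ether gives the lactol, whose open 4-hydroxybutanal form is consumed in a water-tolerant Wittig reaction in which the stabilised alpha-methyl ylide delivers the E trisubstituted enoate, and using the lactol in solution avoids its self-condensation on concentration.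

Step 6
Reactants: 11 tert-butyl (E)-6-hydroxy-2-methylhex-2-enoate
Product: 12 tert-butyl (E)-2-methyl-6-oxohex-2-enoate
Conditions: TEMPO (10 mol %), PhI(OAc)2 (1.1 equiv), CH2Cl2, rt
Reagents that add atoms: none
Why: Oxoammonium-catalysed (TEMPO) oxidation stops at the aldehyde under nearly neutral conditions, so the enoate neither migrates nor isomerises.

Step 7
Reactants: 12 tert-butyl (E)-2-methyl-6-oxohex-2-enoate
Product: 13 tert-butyl (2E,5Z)-6-(tert-butyldimethylsilyloxy)-2-methylhexa-2,5-dienoate
Conditions: TBSOTf (1.1 equiv), Et3N (2 equiv), CH2Cl2, -78 to 0 °C; chromatography on Et3N-deactivated silica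
Reagents that add atoms: tert-butyldimethylsilyl triflate, CC(C)(C)[Si](C)(C)OS(=O)(=O)C(F)(F)F
Why: Soft enolisation (silyl triflate activation, then amine deprotonation) is kinetically Z-selective for unbranched aldehydes; the aldehyde is far more Lewis basic than the tert-butyl enoate, so one equivalent of triflate leaves the ester and the skipped diene alone, and residual E isomer is removed by chromatography.

Step 8
Reactants: 7 methyl 4-(acetoxymethyl)-2-oxo-2H-pyran-3-carboxylate; 13 tert-butyl (2E,5Z)-6-(tert-butyldimethylsilyloxy)-2-methylhexa-2,5-dienoate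
Product: 14 methyl (1R,4S,7S,8S)-5-(acetoxymethyl)-7-[(E)-4-tert-butoxy-3-methyl-4-oxobut-2-enyl]-8-(TBS-oxy)-3-oxo-2-oxabicyclo[2.2.2]oct-5-ene-4-carboxylate (endo adduct: both the C7 and C8 substituents syn to the C5=C6 bridge)
Conditions: [Cu((S,S)-tBu-box)](SbF6)2 (10 mol %), 4 Å molecular sieves, CH2Cl2, -40 to 0 °C
Reagents that add atoms: none
Why: The pyrone C2 carbonyl and the C3 ester bind divalent copper as a six-membered chelate, which lowers the diene LUMO and lets the ligand tert-butyl groups cover one pyrone face; the enol silane then adds in a concerted but asynchronous [4+2] in which its nucleophilic beta carbon leads at pyrone C6 (core C4-C5 bond) and the siloxy carbon closes on pyrone C3 (core C1-C6 bond). The closest known reaction type is the chiral Lewis acid catalysed inverse-electron-demand Diels-Alder reaction of 3-carboalkoxy-2-pyrones with vinyl, cyclic and acyclic beta-substituted enol ethers. The six-membered carbocycle closes by intermolecular suprafacial-suprafacial cycloaddition and appears as a lactone-bridged bicyclo[2.2.2]octene. Core C5 and C6 are cis because the Z geometry of 13 is transferred suprafacially, and their absolute configuration follows from the ligand-shielded pyrone face combined with endo approach, while the two bridgeheads are fixed by the same face and disappear in the next step. Regioselectivity is secured by the polarity match between pyrone C6 and the enol beta carbon, endo and facial selectivity by the rigid two-point chelate with a non-coordinating counter-ion (no silyl transfer), and chemoselectivity by the electron-poor side-chain enoate, which cannot compete for an electron-poor diene. Exo and E-derived isomers are removed by chromatography here, since an exo adduct formed on the same pyrone face would feed the enantiomeric diene series.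

Step 9
Reactants: 14 endo bicyclic lactone adduct
Product: 16 methyl (3R,4S,5S,6S)-2-(acetoxymethyl)-5-[(E)-4-tert-butoxy-3-methyl-4-oxobut-2-enyl]-6-(TBS-oxy)-3,4-dihydroxycyclohex-1-ene-1-carboxylate, via cyclohexadiene ester 15 (not isolated)
Conditions: 2,6-di-tert-butyl-4-methylpyridine (10 mol %), degassed 1,4-dioxane, base-washed glass, 95 °C; cool to 0 °C; then OsO4 (2 mol %), NMO (1.1 equiv), acetone-H2O, 0 °C
Reagents that add atoms: osmium tetroxide (catalytic oxygen carrier), O=[Os](=O)(=O)=O; N-methylmorpholine N-oxide, C[N+]1([O-])CCOCC1; water, O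
Why: Thermal retro-[4+2] loss of CO2 erases the bridgeheads and unveils the C1=C2-C3=C4 diene, which is never concentrated or exposed to acid so that silanol loss to the benzoate is held back, and Upjohn dihydroxylation then selects the distal, most electron-rich C3=C4 bond (C1=C2 is tetrasubstituted and ester-deactivated, the side-chain alkene is an enoate) and adds syn from the face opposite the C5 chain and C6 silyl ether, which sets C3 and C4.

Step 10
Reactants: 16 diol
Product: 17 methyl (3R,4S,5R,6S)-2-(acetoxymethyl)-5-[(E)-4-tert-butoxy-3-methyl-4-oxobut-2-enyl]-3,4,6-tris(TBS-oxy)cyclohex-1-ene-1-carboxylate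
Conditions: TBSOTf (3 equiv), 2,6-lutidine (5 equiv), CH2Cl2, -20 to 0 °C
Reagents that add atoms: tert-butyldimethylsilyl triflate, CC(C)(C)[Si](C)(C)OS(=O)(=O)C(F)(F)F
Why: Silylation with the triflate and a hindered pyridine base is the standard answer to flanked secondary alcohols, and at or below 0 °C the tert-butyl ester, the allylic acetate and the existing silyl ether stay intact.

Step 11
Reactants: 17 tris-TBS acetate ester
Product: 19 tris-TBS butenolide (lactone C=O on C1 and OCH2 on C2; 3R,4S,5R,6S), via hydroxymethyl ester 18 (not isolated)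
Conditions: K2CO3 (0.3 equiv), MeOH, 0 °C to rt
Reagents that add atoms: none
Why: Zemplen-type catalytic transesterification frees the C2 CH2OH group, which the ring alkene holds next to the C1 ester so that 5-exo-trig lactonisation follows at once, and this differentiates the two one-carbon branches while the tert-butyl ester and silyl ethers are inert.

Step 12
Reactants: 19 tris-TBS butenolide
Product: 20 lactol (2,5-dihydrofuran-2-ol fused at C1/C2; carbinol carbon on C1; anomeric mixture)
Conditions: i-Bu2AlH (1.1 equiv), toluene, -78 °C; EtOAc quench, aq potassium sodium tartrate; used crude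
Reagents that add atoms: none
Why: Partial lactone reduction stops at the tetrahedral aluminium hemiacetal at -78 °C, the planar butenolide carbonyl is more electrophilic and accessible than the tert-butyl 2-methylenoate, and acid-free work-up keeps the lactol from dehydrating to the furan.

Step 13
Reactants: 21 1-bromohexane; 22 1-phenyl-1H-tetrazole-5-thiol
Product: 23 5-(hexylsulfanyl)-1-phenyl-1H-tetrazole
Conditions: K2CO3 (1.2 equiv), acetone, reflux
Reagents that add atoms: none
Why: SN2 S-alkylation of the soft thiolate with a primary bromide is routine.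

Step 14
Reactants: 23 5-(hexylsulfanyl)-1-phenyl-1H-tetrazole
Product: 24 5-(hexylsulfonyl)-1-phenyl-1H-tetrazole
Conditions: 30% aq H2O2 (excess), (NH4)6Mo7O24·4H2O (5 mol %), EtOH, 0 °C to rt
Reagents that add atoms: hydrogen peroxide, OO
Why: Molybdate-catalysed peroxide oxidation is the standard preparation of phenyltetrazolyl sulfones, and the substrate has no other oxidisable group.

Step 15
Reactants: 20 lactol; 24 5-(hexylsulfonyl)-1-phenyl-1H-tetrazole
Product: 26 tert-butyl (E)-4-[(3R,4S,5R,6S)-1-[(E)-hept-1-enyl]-2-(hydroxymethyl)-3,4,6-tris(TBS-oxy)cyclohex-1-en-5-yl]-2-methylbut-2-enoate, via ring-opened hydroxy enal 25 (not isolated)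
Conditions: 24 (3.2 equiv), KN(SiMe3)2 (3.0 equiv), DME, -60 °C; then 20, -60 °C to rt
Reagents that add atoms: none
Why: In this Julia-Kocienski olefination the first equivalent of metalated sulfone deprotonates the lactol, whose alkoxide equilibrates with the open enal; addition, Smiles rearrangement and loss of SO2 and tetrazolone then give the alkene, the phenyltetrazolyl/potassium/DME combination being the one that favours E, and keeping the sulfone in slight excess over the amide base spares the gamma hydrogens of the enoate.

Step 16
Reactants: 26 tris-TBS tert-butyl ester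
Product: 27 persilylated pestallic acid P (TBS ethers at C2-CH2O and at C3 C4 C6; TBS ester)
Conditions: TBSOTf (4 equiv), 2,6-lutidine (6 equiv), CH2Cl2, 0 °C to rt; short plug of Et3N-deactivated silica
Reagents that add atoms: tert-butyldimethylsilyl triflate, CC(C)(C)[Si](C)(C)OS(=O)(=O)C(F)(F)F
Why: Silyl triflate activation of the tert-butyl ester carbonyl with loss of isobutene is a known buffered tert-butyl to silyl ester exchange in which no free Brønsted acid can ionise the carbinols next to the diene, and because the same reagent caps the free hydroxyl, any O-to-O silyl migration suffered under the basic conditions of step 15 converges on this one compound.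

Step 17
Reactants: 27 persilylated pestallic acid P
Product: 28 pestallic acid P
Conditions: HF·pyridine, excess pyridine, THF, 0 °C to rt (plastic vessel)
Reagents that add atoms: none
Why: Fluoride-induced Si-O cleavage, driven by the strong Si-F bond, removes the four silyl ethers and the silyl ester in one operation, and the pyridine buffer keeps the medium too weakly acidic to ionise the C3 and C6 carbinols.

Compound list
1 | dimethyl malonate | COC(=O)CC(=O)OC | starting material
2 | 4,4-dimethoxybutan-2-one | COC(OC)CC(C)=O | starting material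
3 | dimethyl 2-(4,4-dimethoxybutan-2-ylidene)malonate | COC(=O)C(C(=O)OC)=C(C)CC(OC)OC | intermediate
4 | dimethyl 2-(4-oxobutan-2-ylidene)malonate | COC(=O)C(C(=O)OC)=C(C)CC=O | intermediate
5 | methyl 4-methyl-2-oxo-2H-pyran-3-carboxylate | COC(=O)C1=C(C)C=COC1=O | intermediate
6 | methyl 4-(bromomethyl)-2-oxo-2H-pyran-3-carboxylate | COC(=O)C1=C(CBr)C=COC1=O | intermediate
7 | methyl 4-(acetoxymethyl)-2-oxo-2H-pyran-3-carboxylate | COC(=O)C1=C(COC(C)=O)C=COC1=O | intermediate
8 | 2,3-dihydrofuran | C1=COCC1 | starting material
9 | tert-butyl 2-(triphenylphosphoranylidene)propanoate | CC(C(=O)OC(C)(C)C)=P(c1ccccc1)(c1ccccc1)c1ccccc1 | starting material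
10 | tetrahydrofuran-2-ol | OC1CCCO1 | intermediate
11 | tert-butyl (E)-6-hydroxy-2-methylhex-2-enoate | OCCC/C=C(\C)C(=O)OC(C)(C)C | intermediate
12 | tert-butyl (E)-2-methyl-6-oxohex-2-enoate | O=CCC/C=C(\C)C(=O)OC(C)(C)C | intermediate
13 | tert-butyl (2E,5Z)-6-(TBS-oxy)-2-methylhexa-2,5-dienoate | CC(C)(C)[Si](C)(C)O/C=C\C/C=C(\C)C(=O)OC(C)(C)C | intermediate
14 | endo 2-oxabicyclo[2.2.2]oct-5-en-3-one adduct (1R,4S,7S,8S) | COC(=O)[C@@]12C(COC(C)=O)=C[C@@H](OC1=O)[C@H](C/C=C(\C)C(=O)OC(C)(C)C)[C@@H]2O[Si](C)(C)C(C)(C)C | intermediate
15 | methyl (5S,6S)-2-(acetoxymethyl)-5-[(E)-4-tert-butoxy-3-methyl-4-oxobut-2-enyl]-6-(TBS-oxy)cyclohexa-1,3-diene-1-carboxylate | COC(=O)C1=C(COC(C)=O)C=C[C@H](C/C=C(\C)C(=O)OC(C)(C)C)[C@@H]1O[Si](C)(C)C(C)(C)C | intermediate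
16 | (3R,4S,5S,6S) 3,4-diol of 15 | COC(=O)C1=C(COC(C)=O)[C@@H](O)[C@@H](O)[C@H](C/C=C(\C)C(=O)OC(C)(C)C)[C@@H]1O[Si](C)(C)C(C)(C)C | intermediate
17 | tris-TBS acetate methyl ester (3R,4S,5R,6S) | COC(=O)C1=C(COC(C)=O)[C@@H](O[Si](C)(C)C(C)(C)C)[C@@H](O[Si](C)(C)C(C)(C)C)[C@H](C/C=C(\C)C(=O)OC(C)(C)C)[C@@H]1O[Si](C)(C)C(C)(C)C | intermediate
18 | tris-TBS 2-(hydroxymethyl) methyl ester | COC(=O)C1=C(CO)[C@@H](O[Si](C)(C)C(C)(C)C)[C@@H](O[Si](C)(C)C(C)(C)C)[C@H](C/C=C(\C)C(=O)OC(C)(C)C)[C@@H]1O[Si](C)(C)C(C)(C)C | intermediate
19 | tris-TBS C1/C2-fused butenolide | C12=C(COC1=O)[C@@H](O[Si](C)(C)C(C)(C)C)[C@@H](O[Si](C)(C)C(C)(C)C)[C@H](C/C=C(\C)C(=O)OC(C)(C)C)[C@@H]2O[Si](C)(C)C(C)(C)C | intermediate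
20 | tris-TBS lactol (anomeric mixture) | C12=C(COC1O)[C@@H](O[Si](C)(C)C(C)(C)C)[C@@H](O[Si](C)(C)C(C)(C)C)[C@H](C/C=C(\C)C(=O)OC(C)(C)C)[C@@H]2O[Si](C)(C)C(C)(C)C | intermediate
21 | 1-bromohexane | CCCCCCBr | starting material
22 | 1-phenyl-1H-tetrazole-5-thiol | Sc1nnnn1-c1ccccc1 | starting material
23 | 5-(hexylsulfanyl)-1-phenyl-1H-tetrazole | CCCCCCSc1nnnn1-c1ccccc1 | intermediate
24 | 5-(hexylsulfonyl)-1-phenyl-1H-tetrazole | CCCCCCS(=O)(=O)c1nnnn1-c1ccccc1 | intermediate
25 | ring-opened hydroxy enal (C1-CHO, C2-CH2OH) | O=CC1=C(CO)[C@@H](O[Si](C)(C)C(C)(C)C)[C@@H](O[Si](C)(C)C(C)(C)C)[C@H](C/C=C(\C)C(=O)OC(C)(C)C)[C@@H]1O[Si](C)(C)C(C)(C)C | intermediate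
26 | tris-TBS tert-butyl ester of pestallic acid P | CCCCC/C=C/C1=C(CO)[C@@H](O[Si](C)(C)C(C)(C)C)[C@@H](O[Si](C)(C)C(C)(C)C)[C@H](C/C=C(\C)C(=O)OC(C)(C)C)[C@@H]1O[Si](C)(C)C(C)(C)C | intermediate
27 | persilylated pestallic acid P (four TBS ethers, TBS ester) | CCCCC/C=C/C1=C(CO[Si](C)(C)C(C)(C)C)[C@@H](O[Si](C)(C)C(C)(C)C)[C@@H](O[Si](C)(C)C(C)(C)C)[C@H](C/C=C(\C)C(=O)O[Si](C)(C)C(C)(C)C)[C@@H]1O[Si](C)(C)C(C)(C)C | intermediate
28 | pestallic acid P, (E)-4-[(3R,4S,5R,6S)-1-[(E)-hept-1-enyl]-3,4,6-trihydroxy-2-(hydroxymethyl)cyclohex-1-en-5-yl]-2-methylbut-2-enoic acid (core numbering) | CCCCC/C=C/C1=C(CO)[C@@H](O)[C@@H](O)[C@H](C/C=C(\C)C(=O)O)[C@@H]1O | target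

Total step count: 17. Longest linear sequence: 12 steps (1-4, 8-12, 15-17).

Steps most likely to fail

1. Step 8. The C4 acetoxymethyl group crowds the C3 terminus of the pyrone. The cycloaddition may therefore be slow, the endo and facial preferences may erode, or the enol silane may add stepwise with ring opening of the pyrone.
Fallback: starting from 7 and 13, the cycloaddition is run without Lewis acid under high pressure (about 10 kbar, CH2Cl2, rt). This is the classical way to force hindered 2-pyrones to react below the temperature of CO2 loss. It should give the endo adduct as a racemate, that is 14 together with its mirror image, ent-adduct F1. Preparative chromatography on a chiral stationary phase rejoins the route at 14.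

2. Step 9. At the temperature needed for cycloreversion the diene may lose silanol across C5-C6 and aromatise. The osmylation may also be incompletely site- or face-selective.
Fallback: starting from 14, CO2 is not expelled. The bridge oxygen already sits on C4 trans to the C5 chain, so it is kept as the C4 hydroxyl.
- K2CO3/MeOH removes the acetate, and the freed C2 CH2O group opens the strained bridge by translactonisation to give gamma-lactone allylic alcohol F2. Its C1 configuration is inconsequential.
- VO(acac)2/t-BuOOH epoxidises C2=C3 syn to the C4 hydroxyl (hydroxyl-directed epoxidation) to give epoxy lactone F3.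
- Krapcho demethoxycarbonylation (LiCl, wet DMSO, heat) releases the lactone enolate at C1. This enolate expels the epoxide oxygen from C2 (E1cB) and leaves butenolide diol F4 with cis C3 and C4 hydroxyls.
- TBSOTf/2,6-lutidine rejoins the route at 19.

3. Step 15. The lactol may open too slowly, may dehydrate to the furan, or may suffer tetrazolyl transfer to the primary alkoxide. The hindered enal may also give poor E selectivity.
Fallback: starting from 20, a Wittig reaction is used, a reaction that is routine on lactols. Hexylidenetriphenylphosphorane (hexyltriphenylphosphonium bromide, NaN(SiMe3)2, THF, -78 °C to rt) should give (Z)-heptenyl isomer F5. Catalytic I2 in CH2Cl2 under visible light then equilibrates the strained Z diene to the E diene and rejoins the route at 26.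

Further compounds
F1 | step 8 | ent-adduct (mirror image of 14) | COC(=O)[C@]12C(COC(C)=O)=C[C@H](OC1=O)[C@@H](C/C=C(\C)C(=O)OC(C)(C)C)[C@H]2O[Si](C)(C)C(C)(C)C
F2 | step 9 | gamma-lactone allylic alcohol (C1 bears CO2Me and the lactone C=O, OCH2 on C2, C2=C3, free C4-OH) | COC(=O)[C@]12C(=O)OCC1=C[C@@H](O)[C@H](C/C=C(\C)C(=O)OC(C)(C)C)[C@@H]2O[Si](C)(C)C(C)(C)C
F3 | step 9 | epoxy lactone (C2-C3 epoxide syn to C4-OH) | COC(=O)[C@]12C(=O)OC[C@@]13O[C@H]3[C@@H](O)[C@H](C/C=C(\C)C(=O)OC(C)(C)C)[C@@H]2O[Si](C)(C)C(C)(C)C
F4 | step 9 | butenolide diol (C3-OH and C4-OH free, C6-OTBS) | C12=C(COC1=O)[C@@H](O)[C@@H](O)[C@H](C/C=C(\C)C(=O)OC(C)(C)C)[C@@H]2O[Si](C)(C)C(C)(C)C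
F5 | step 15 | (Z)-heptenyl isomer of 26 | CCCCC/C=C\C1=C(CO)[C@@H](O[Si](C)(C)C(C)(C)C)[C@@H](O[Si](C)(C)C(C)(C)C)[C@H](C/C=C(\C)C(=O)OC(C)(C)C)[C@@H]1O[Si](C)(C)C(C)(C)C
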